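## The problem

Compound 32 is a 3,5-diformylphloroglucinol joined through a benzylic methine (C7′, which also carries an isobutyl group) to the quaternary carbon C1 of an octalin. The labels used throughout are: ring A = C1 (quaternary; methyl and C7′)–C2 (vinyl CH)–C3 (sp2 fusion carbon)–C8 (fusion CH)–C9–C10; ring B = C3–C4 (CHMe)–C5–C6–C7 (CH bearing the carbinol carbon C11)–C8; the arene is C1′–C6′. Five stereocentres must be set: the contiguous, crowded pair C7′/C1 between arene and ring, and the ring triad C4/C7/C8, in which the C7 and C8 appendages are trans and the C4 methyl lies on the face of C8–H. The C7′/C1 pair cannot usefully direct the ring triad, so each group needs its own source of absolute configuration; inside the triad, C7 can direct C8 (vicinal), and C7/C8 can direct C4 once ring A locks ring B. The tertiary alcohol at C11 and the C2=C3 alkene do not tolerate strong protic or Lewis acids, and the aldehydes and the free, easily oxidised phloroglucinol do not tolerate organometallic or radical-oxygen chemistry, so they must appear last. The enabling feature is that C7 and C8 are β and α to C3: with C3 as a ketone carbon, ring B is a cyclohexanone that accepts the C11 unit at C7 by conjugate addition and the C9–C10–C1 arm at C8 by alkylation of the enolate so formed.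

## Retrosynthesis

**32 ⇒ 31 ⇒ 26 (three O–CH3 bonds; C3′–CHO and C5′–CHO).** The phenols are released last from trimethyl ether 31, where every methoxy group is ortho or para to two formyl groups and therefore cleavable by a thiolate under basic conditions that spare C11–OH and the alkene. The formyl groups are cut next, back to arene 26. C3′–H and C5′–H each lie between two methoxy groups, so directed lithiation finds them without ambiguity. A Lewis-acid formylation would ionise the tertiary alcohol, and carrying aldehydes through the organometallic steps would cost protecting groups. The forward steps must tolerate a free tertiary alkoxide and an allylic framework.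

**26 ⇒ 25 (C11–O).** The carbinol is traced to the isopropenyl group of diene 25 by Markovnikov hydration. Doing this late means no tertiary-alcohol protecting group has to pass through enolate and triflation chemistry. Doing it before formylation keeps aldehydes away from O2 and a metal hydride. The forward reaction must choose the 1,1-disubstituted alkene over the hindered trisubstituted C2=C3 alkene.

**25 ⇒ 24 ⇒ 22 (C4–CH3; C2–H back to C2=O).** The C4 methyl is cut by conjugate addition to enone 22 (C2 ketone, C3=C4). The enolate is held as vinyl triflate 24 and reduced, which puts the alkene at C2=C3 regiospecifically because C1 is quaternary. The neighbouring cut, an SN2′ methylation of a C2 allylic ester, would tie C4 to a C2 carbinol configuration that the ring closure does not control. Its anti mode would also need the leaving group pseudoaxial on the face of the C1 methyl, which the ring A chair with an equatorial C7′ substituent disfavours. The enone erases C2 and lets the conformation of ring B decide. The forward reaction needs axial delivery of methyl to C4 on the face of C8–H.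

**22 ⇒ 21 ⇒ 20 ⇒ 19 ⇒ 17 (C2–C3; ring A).** Ring A is opened at C2–C3. C3 must be the nucleophile, which rules out an aldol closure, so it becomes a vinyl triflate (19, 20) that adds to the C2 aldehyde in a Nozaki–Hiyama–Kishi closure to give 21. A reductive carbonyl coupling of a keto aldehyde would need the C4 methyl installed beforehand on an epimerisable ketone; it is kept as a fallback. The precursor, ketone 17, is monocyclic. The forward sequence asks for kinetic enolisation toward C4 and a 6-membered ring closure onto a neopentyl aldehyde.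

**17 ⇒ 13 + 14 + 15 (C7–C11 and C8–C9).** Both substituents of ring B are removed at once. Enone 14 takes the isopropenyl group of 15 at C7 under chiral copper catalysis, and the resulting enolate 16 is alkylated at C8 by iodide 13. This divides the target into a commodity enone, a commodity Grignard reagent and one fragment that holds C7′, C1 and the arene. It sets C7 by catalyst and C8 by C7. Cutting only one of the two bonds would give a 2- or 3-substituted cyclohexanone whose regiodefined enolate is hard to reach. The forward reaction needs face selectivity at C7 and clean C-alkylation by an unactivated primary iodide.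

**13 ⇒ 12 ⇒ 10 ⇒ 9 ⇒ 8 ⇒ 7 (functional groups at C9 and C2; the third aryl ether).** The iodide is traced to alcohol 12 and on to the allyl group of 10, whose terminal carbon is excised. The acetal at C2 and the third methoxy group both come from the lactone of 7: reduction to lactol 8, O-methylation of the ring-opened phenoxide to aldehyde 9, and acetalisation. Using the lactone as the common source of C2 and the C6′ oxygen avoids any separate arene–chain bond formation.

**7 ⇒ 5 ⇒ 3 (C1–CH3 and C1–C10).** The quaternary centre is made by two enolate alkylations of lactone 3. The ring holds the C7′ isobutyl group pseudoaxial (peri 5-methoxy group), so the second electrophile enters trans to it. Allyl first, methyl second therefore gives methyl trans and allyl cis to isobutyl, as required. The reverse order would give the C1 epimer.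

**3 ⇒ 1 + 2 (C7′–isobutyl).** The remaining stereocentre is cut at the C7′–CH2 bond: copper-catalysed asymmetric conjugate addition of Grignard reagent 2 to coumarin 1. The coumarin supplies the arene, two of its oxygen substituents, C7′, C1 and C2 in one commercial compound.

## Roads not taken

**Alternative 1:** The arene is made last. Malonyl dichloride A2, carrying the whole terpene on its central carbon, would C-acylate both α-carbons of keto diester A3, forming C2′–C3′ and C5′–C6′ and aromatising to isophthalate A1.
- Merits: the phenols emerge free, so no late aromatic substitution and no O-demethylation are needed. In this respect the route is better than the chosen plan, which has to set two known but demanding late steps (17 and 18) against it.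
- Weak points: the acylating carbon of A2 hangs on a neopentyl-type secondary centre next to quaternary C1, where C-acylation is slow and O-acylation to pyranones competes. The two esters of A1 must then be brought to aldehydes on a free, chelating phloroglucinol, where ortho-hydroxybenzyl alcohols are fragile. The road also gives nothing toward C4/C7/C8 or C7′/C1.
- Comparison: C7′ would have to be set without the lactone template that steps 1–3 use, and a full sesquiterpene synthesis is still needed, so the total is not shorter.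

**Alternative 2:** Rings A and B are cut together (C3–C8 and C4–C5). Trienone A5 would cyclise thermally to cis-fused octalone A4.
- Merits: both rings and the C4 and C8 centres form in one metal-free step. This is better ring-forming economy than the chosen plan, which needs steps 9 and 12 for the same two rings.
- Weak points: A5 needs a trisubstituted diene with the tether cis to the bulky silyloxy-isopropyl group, the less stable geometry. The facial and endo/exo preference rests only on the C1 centre in the tether. C7 is left as an sp2 carbon in A4, so it would have to be set later by hydrogenating a hindered trisubstituted alkene, with no clear reason for the trans C7/C8 result. The C2 ketone of A4 still needs the triflate-reduction sequence used here.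
- Comparison: the chosen plan sets against the higher bond count a catalyst-controlled C7 and an anti-alkylated C8 from commodity partners.

**Alternative 3:** Ring B is cut at C3–C4. Pd(PPh3)4 would ionise (Z)-allylic carbonate A7, and the lithium enolate of its C2 ketone would attack C4 to give octalone A6.
- Merits: C4 comes stereospecifically from a carbinol centre, and the enolate regiochemistry is unambiguous because C1 is quaternary. For C4 this is arguably more secure than the substrate-controlled cuprate addition of step 14, against which the chosen plan sets a conformational argument and a fallback.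
- Weak points: a non-stabilised ketone enolate can attack through the metal as well as anti to it, which undermines net retention. The (Z)-derived allyl complex can isomerise before closure. C7 and C8 must already stand in A7 as an acyclic pair, needing their own asymmetric chemistry. The C5=C6 alkene of A6 costs a later selective hydrogenation.
- Comparison: the chosen plan makes C7/C8 in a single three-component step.

Key step: step 9

Assumption: the antipode of the ferrocenyl diphosphine needed in steps 1 and 9 is assigned by a test reaction (both antipodes are commercial); 2 and 15 are bought as solutions. Changes of R/S descriptors along the route reflect changes in CIP priority only, not inversion.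

## Route

Step 1
Reactants: 1 5,7-dimethoxycoumarin; 2 isobutylmagnesium bromide
Product: 3 (4S)-4-isobutyl-5,7-dimethoxychroman-2-one
Conditions: CuBr·SMe2 (5 mol %), Josiphos-type ferrocenyl diphosphine (6 mol %), 2 (1.3 equiv, slow addition), CH2Cl2–t-BuOMe, −78 °C; aq. NH4Cl
Reagents that add atoms: none
Why: Copper-catalysed asymmetric conjugate addition of a Grignard reagent to a coumarin; the chiral monovalent copper–diphosphine complex delivers isobutyl to one face of C4 of the coumarin and so sets C7′ (S), and the aryl ester enolate is protonated on work-up.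

Step 2
Reactants: 3 (4S)-4-isobutyl-5,7-dimethoxychroman-2-one
Product: 5 (3S,4S)-3-allyl-4-isobutyl-5,7-dimethoxychroman-2-one, via lithium enolate 4 (not isolated)
Conditions: LiN(SiMe3)2 (1.1 equiv), THF, −78 °C; allyl bromide, −78 → −40 °C
Reagents that add atoms: allyl bromide, C=CCBr
Why: Lactone enolate alkylation; the isobutyl group, held pseudoaxial by the peri 5-methoxy group, shields one face so allyl enters trans, and since this centre is planarised again in step 3 its ratio does not matter.

Step 3
Reactants: 5 (3S,4S)-3-allyl-4-isobutyl-5,7-dimethoxychroman-2-one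
Product: 7 (3R,4R)-3-allyl-4-isobutyl-5,7-dimethoxy-3-methylchroman-2-one, via lithium enolate 6 (not isolated)
Conditions: LiN(i-Pr)2 (1.3 equiv), THF–DMPU, −78 → −50 °C; MeI, −78 → −20 °C
Reagents that add atoms: iodomethane, IC
Why: Second enolate alkylation creating quaternary C1: iodomethane approaches enolate 6 anti to the pseudoaxial isobutyl group, placing methyl trans and allyl cis to isobutyl, which is the C7′/C1 relationship of the target; low temperature limits loss of aryloxide to a ketene.

Step 4
Reactants: 7 (3R,4R)-3-allyl-4-isobutyl-5,7-dimethoxy-3-methylchroman-2-one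
Product: 8 (3R,4R)-3-allyl-4-isobutyl-5,7-dimethoxy-3-methylchroman-2-ol (both anomers)
Conditions: i-Bu2AlH (1.1 equiv), CH2Cl2, −78 °C; aq. potassium sodium tartrate
Reagents that add atoms: none
Why: Partial reduction of an aryl lactone to the lactol with an aluminium hydride at low temperature; the α-quaternary centre retards over-reduction.

Step 5
Reactants: 8 (3R,4R)-3-allyl-4-isobutyl-5,7-dimethoxy-3-methylchroman-2-ol
Product: 9 (2R)-2-methyl-2-[(1R)-3-methyl-1-(2,4,6-trimethoxyphenyl)butyl]pent-4-enal
Conditions: K2CO3, MeI, DMF, rt → 40 °C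
Reagents that add atoms: iodomethane, IC
Why: Under base the lactol equilibrates with the ring-opened phenoxide aldehyde, and Williamson O-methylation of the phenoxide traps the open form; the aldehyde is α-quaternary and cannot enolise or condense.

Step 6
Reactants: 9 (2R)-2-methyl-2-[(1R)-3-methyl-1-(2,4,6-trimethoxyphenyl)butyl]pent-4-enal
Product: 10 (4R)-5,5-dimethoxy-4-methyl-4-[(1R)-3-methyl-1-(2,4,6-trimethoxyphenyl)butyl]pent-1-ene
Conditions: HC(OMe)3, TsOH·H2O (cat.), MeOH, 40 °C; Et3N quench
Reagents that add atoms: trimethyl orthoformate, COC(OC)OC; methanol, CO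
Why: Acid-catalysed acetalisation with an orthoester as water scavenger masks the neopentyl aldehyde C2 for the organometallic steps.

Step 7
Reactants: 10 (4R)-5,5-dimethoxy-4-methyl-4-[(1R)-3-methyl-1-(2,4,6-trimethoxyphenyl)butyl]pent-1-ene
Product: 12 (3R)-4,4-dimethoxy-3-methyl-3-[(1R)-3-methyl-1-(2,4,6-trimethoxyphenyl)butyl]butan-1-ol, via aldehyde 11 (not isolated)
Conditions: OsO4 (2 mol %), NaIO4 (4 equiv), 2,6-lutidine, dioxane–H2O (3:1), rt; filter and concentrate; NaBH4, MeOH, 0 °C
Reagents that add atoms: sodium periodate, [Na+].[O-]I(=O)(=O)=O (terminal oxygen source); osmium tetroxide, O=[Os](=O)(=O)=O (oxygen carrier)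
Why: Lemieux–Johnson cleavage (osmylation, then periodate glycol fission) removes the terminal allyl carbon without exposing the ozone-sensitive trimethoxyarene to ozone, and borohydride reduces crude aldehyde 11 to the C9 alcohol.

Step 8
Reactants: 12 (3R)-4,4-dimethoxy-3-methyl-3-[(1R)-3-methyl-1-(2,4,6-trimethoxyphenyl)butyl]butan-1-ol
Product: 13 2-[(3R,4R)-3-(dimethoxymethyl)-1-iodo-3,6-dimethylheptan-4-yl]-1,3,5-trimethoxybenzene
Conditions: I2, PPh3, imidazole, CH2Cl2, 0 °C → rt
Reagents that add atoms: iodine, [I][I]
Why: Appel-type iodination: the alkoxyphosphonium ion is displaced by iodide in an SN2 reaction at unhindered C9, and imidazole keeps the medium non-acidic for the acetal.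

Step 9
Reactants: 14 cyclohex-2-en-1-one; 15 isopropenylmagnesium bromide; 13 2-[(3R,4R)-3-(dimethoxymethyl)-1-iodo-3,6-dimethylheptan-4-yl]-1,3,5-trimethoxybenzene
Product: 17 (2R,3S)-2-[(3R,4R)-3-(dimethoxymethyl)-3,6-dimethyl-4-(2,4,6-trimethoxyphenyl)heptyl]-3-(prop-1-en-2-yl)cyclohexan-1-one, via magnesium enolate 16 (not isolated)
Conditions: CuBr·SMe2 (5 mol %), Josiphos-type ferrocenyl diphosphine (6 mol %), 14 (3.3 equiv), 15 (3.0 equiv, slow addition), t-BuOMe, −78 °C; then DMPU, 13 (1.0 equiv), −78 °C → rt; aq. NH4Cl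
Reagents that add atoms: none
Why: The chiral monovalent copper–diphosphine complex, alkylated by 15, binds the enone as a π-complex, adds oxidatively at C7 to a trivalent copper σ-species and forms the C7–C11 bond by reductive elimination, leaving bromomagnesium enolate 16 with its double bond fixed between C3 and C8. The closest known reaction type is the copper/ferrocenyl-diphosphine-catalysed addition of Grignard reagents to cyclic enones with trapping of the magnesium enolate by an alkyl halide in the presence of a polar cosolvent. No ring is closed; three components are joined around ring B. C7 (S) is set by the ligand, which selects the enone face. C8 (R) is set by the new C7 substituent: the isopropenyl group sits pseudoaxial next to the enolate carbon and 13 attacks from the opposite face, giving the trans ketone, which is also the thermodynamic epimer. The step needs C- over O-alkylation, mono- over polyalkylation and no proton exchange that would move the enolate toward C4; the unhindered primary iodide (the quaternary carbon is two atoms from C9), DMPU to loosen enolate aggregates and a threefold excess of 16 over the valuable iodide serve these ends, and a slight excess of 14 over 15 leaves no Grignard reagent to couple with 13 under copper catalysis. Because 13 is a single enantiomer, any minor enantiomer of 16 ends up as a diastereomer of 17 that chromatography can remove.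

Step 10
Reactants: 17 (2R,3S)-2-[(3R,4R)-3-(dimethoxymethyl)-3,6-dimethyl-4-(2,4,6-trimethoxyphenyl)heptyl]-3-(prop-1-en-2-yl)cyclohexan-1-one
Product: 19 (5S,6R)-6-[(3R,4R)-3-(dimethoxymethyl)-3,6-dimethyl-4-(2,4,6-trimethoxyphenyl)heptyl]-5-(prop-1-en-2-yl)cyclohex-1-en-1-yl trifluoromethanesulfonate, via potassium enolate 18 (not isolated)
Conditions: KN(SiMe3)2 (1.2 equiv), THF, −78 °C; PhNTf2, −78 → 0 °C
Reagents that add atoms: N-phenylbis(trifluoromethanesulfonimide), O=S(=O)(N(c1ccccc1)S(=O)(=O)C(F)(F)F)C(F)(F)F
Why: Kinetic deprotonation at −78 °C removes a C4 methylene proton in preference to the hindered tertiary C8–H, and O-sulfonylation fixes the C3=C4 enol triflate without epimerising C8.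

Step 11
Reactants: 19 (5S,6R)-6-[(3R,4R)-3-(dimethoxymethyl)-3,6-dimethyl-4-(2,4,6-trimethoxyphenyl)heptyl]-5-(prop-1-en-2-yl)cyclohex-1-en-1-yl trifluoromethanesulfonate
Product: 20 (2R)-2-methyl-2-[(1R)-3-methyl-1-(2,4,6-trimethoxyphenyl)butyl]-4-[(1R,6S)-6-(prop-1-en-2-yl)-2-(trifluoromethanesulfonyloxy)cyclohex-2-en-1-yl]butanal
Conditions: TsOH·H2O (10 mol %), acetone–H2O (10:1), rt
Reagents that add atoms: water, O
Why: Acid-catalysed acetal hydrolysis; the enol triflate, the isopropenyl group and the aryl ethers are stable to dilute acid at room temperature.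

Step 12
Reactants: 20 (2R)-2-methyl-2-[(1R)-3-methyl-1-(2,4,6-trimethoxyphenyl)butyl]-4-[(1R,6S)-6-(prop-1-en-2-yl)-2-(trifluoromethanesulfonyloxy)cyclohex-2-en-1-yl]butanal
Product: 21 (2R,4aR,5S)-2-methyl-2-[(1S)-3-methyl-1-(2,4,6-trimethoxyphenyl)butyl]-5-(prop-1-en-2-yl)-1,2,3,4,4a,5,6,7-octahydronaphthalen-1-ol (both C2 carbinol epimers)
Conditions: CrCl2 (6 equiv), NiCl2 (2 mol %), degassed DMF (0.01 M), rt
Reagents that add atoms: none
Why: Intramolecular Nozaki–Hiyama–Kishi reaction: zerovalent nickel inserts into the vinyl triflate, transmetalation gives a vinyl species of trivalent chromium that adds to the aldehyde, forming C2–C3 and closing ring A as a 6-membered ring; the C2 configuration is irrelevant because step 13 oxidises it.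

Step 13
Reactants: 21 (2R,4aR,5S)-2-methyl-2-[(1S)-3-methyl-1-(2,4,6-trimethoxyphenyl)butyl]-5-(prop-1-en-2-yl)-1,2,3,4,4a,5,6,7-octahydronaphthalen-1-ol
Product: 22 (2R,4aR,5S)-2-methyl-2-[(1R)-3-methyl-1-(2,4,6-trimethoxyphenyl)butyl]-5-(prop-1-en-2-yl)-3,4,4a,5,6,7-hexahydronaphthalen-1(2H)-one
Conditions: Dess–Martin periodinane, NaHCO3, CH2Cl2, rt
Reagents that add atoms: none
Why: Dess–Martin oxidation of the allylic alcohol under buffered, neutral conditions gives the s-cis enone and merges both carbinol epimers.

Step 14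
Reactants: 22 (2R,4aR,5S)-2-methyl-2-[(1R)-3-methyl-1-(2,4,6-trimethoxyphenyl)butyl]-5-(prop-1-en-2-yl)-3,4,4a,5,6,7-hexahydronaphthalen-1(2H)-one
Product: 24 (2R,4aR,5S,8R)-2,8-dimethyl-2-[(1S)-3-methyl-1-(2,4,6-trimethoxyphenyl)butyl]-5-(prop-1-en-2-yl)-2,3,4,4a,5,6,7,8-octahydronaphthalen-1-yl trifluoromethanesulfonate, via lithium enolate 23 (not isolated)
Conditions: Me2CuLi (from CuI and 2 MeLi), Et2O, −78 → −30 °C; then N-(5-chloropyridin-2-yl)bis(trifluoromethanesulfonimide), THF, −78 → 0 °C
Reagents that add atoms: lithium dimethylcuprate, [Li+].C[Cu-]C (made from methyllithium, C[Li], and CuI); N-(5-chloropyridin-2-yl)bis(trifluoromethanesulfonimide) (Comins' reagent), O=S(=O)(N(c1ccc(Cl)cn1)S(=O)(=O)C(F)(F)F)C(F)(F)F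
Why: Gilman cuprate conjugate addition to an s-cis enone followed by O-triflation of the regiodefined enolate; methyl attacks C4 axially on the face of C8–H through a chair-like ring B that keeps the C7 and C8 substituents equatorial, whereas the other face needs a twist-boat and puts the methyl in the enolate plane against the C2 oxygen (allylic 1,3-strain), so C4 (R) is set by C7/C8.

Step 15
Reactants: 24 (2R,4aR,5S,8R)-2,8-dimethyl-2-[(1S)-3-methyl-1-(2,4,6-trimethoxyphenyl)butyl]-5-(prop-1-en-2-yl)-2,3,4,4a,5,6,7,8-octahydronaphthalen-1-yl trifluoromethanesulfonate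
Product: 25 (2S,4aR,5S,8R)-2,8-dimethyl-2-[(1S)-3-methyl-1-(2,4,6-trimethoxyphenyl)butyl]-5-(prop-1-en-2-yl)-2,3,4,4a,5,6,7,8-octahydronaphthalene
Conditions: Pd(OAc)2 (5 mol %), PPh3 (10 mol %), n-Bu3N (3 equiv), HCO2H (2 equiv), DMF, 60 °C
Reagents that add atoms: none
Why: Palladium-catalysed formate reduction of a vinyl triflate: oxidative addition to zerovalent palladium, formate exchange, decarboxylation and reductive elimination replace the triflate by hydrogen and leave the alkene at C2=C3.

Step 16
Reactants: 25 (2S,4aR,5S,8R)-2,8-dimethyl-2-[(1S)-3-methyl-1-(2,4,6-trimethoxyphenyl)butyl]-5-(prop-1-en-2-yl)-2,3,4,4a,5,6,7,8-octahydronaphthalene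
Product: 26 2-[(1S,4R,6S,8aR)-4,6-dimethyl-6-[(1S)-3-methyl-1-(2,4,6-trimethoxyphenyl)butyl]-1,2,3,4,6,7,8,8a-octahydronaphthalen-1-yl]propan-2-ol
Conditions: Mn(dpm)3 (10 mol %; dpm = 2,2,6,6-tetramethylheptane-3,5-dionate), PhSiH3 (2 equiv), O2 (1 atm), i-PrOH–CH2Cl2, 0 °C; then PPh3
Reagents that add atoms: dioxygen, O=O
Why: Mukaiyama hydration: hydrogen-atom transfer from a manganese hydride to the terminal CH2 of the 1,1-disubstituted alkene gives the tertiary C11 radical, which is trapped by O2 and reduced to the alcohol; the trisubstituted C2=C3 alkene, flanked by quaternary C1, should react much more slowly.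

Step 17
Reactants: 26 2-[(1S,4R,6S,8aR)-4,6-dimethyl-6-[(1S)-3-methyl-1-(2,4,6-trimethoxyphenyl)butyl]-1,2,3,4,6,7,8,8a-octahydronaphthalen-1-yl]propan-2-ol
Product: 31 2,4,6-trimethoxy-5-[(1S)-1-[(2S,4aR,5S,8R)-5-(2-hydroxypropan-2-yl)-2,8-dimethyl-2,3,4,4a,5,6,7,8-octahydronaphthalen-2-yl]-3-methylbutyl]benzene-1,3-dicarbaldehyde, via aryllithium 27 (not isolated), via lithium aminoalkoxide 28 (not isolated), via aryllithium 29 (not isolated), via bis(aminoalkoxide) 30 (not isolated)
Conditions: n-BuLi (2.2 equiv), TMEDA, THF, 0 °C; DMF (1.1 equiv), −78 → 0 °C; n-BuLi (1.3 equiv), 0 °C; DMF (3 equiv); cold 1 M HCl work-up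
Reagents that add atoms: N,N-dimethylformamide, CN(C)C=O
Why: Directed ortho-metalation and formylation run twice in one flask: C3′–H, between two methoxy groups, is lithiated after the C11 hydroxyl has consumed the first equivalent of base and is quenched with DMF; the resulting α-amino alkoxide 28 acts as a protected aldehyde during the second lithiation at C5′, and dilute acid releases both formyl groups.

Step 18
Reactants: 31 2,4,6-trimethoxy-5-[(1S)-1-[(2S,4aR,5S,8R)-5-(2-hydroxypropan-2-yl)-2,8-dimethyl-2,3,4,4a,5,6,7,8-octahydronaphthalen-2-yl]-3-methylbutyl]benzene-1,3-dicarbaldehyde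
Product: 32 2,4,6-trihydroxy-5-[(1S)-1-[(2S,4aR,5S,8R)-5-(2-hydroxypropan-2-yl)-2,8-dimethyl-2,3,4,4a,5,6,7,8-octahydronaphthalen-2-yl]-3-methylbutyl]benzene-1,3-dicarbaldehyde (CNP0200991.2)
Conditions: NaSEt (10 equiv), DMF, 110–120 °C; cold 1 M HCl work-up
Reagents that add atoms: none
Why: Nucleophilic O-demethylation (SN2 at methyl by thiolate): each methoxy group is ortho or para to two formyl groups, so each aryloxide is a good leaving group; the basic medium spares the tertiary alcohol and the alkene, and the aldehydes are held as unreactive vinylogous carboxylates until acidification.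

## Compound list

1 | 5,7-dimethoxycoumarin | COc1cc(OC)c2ccc(=O)oc2c1 | starting material
2 | isobutylmagnesium bromide | CC(C)C[Mg]Br | starting material
3 | (4S)-4-isobutyl-5,7-dimethoxychroman-2-one | CC(C)C[C@@H]1c2c(OC)cc(OC)cc2OC(=O)C1 | intermediate
4 | lithium enolate of 3 | CC(C)C[C@@H]1c2c(OC)cc(OC)cc2OC(O[Li])=C1 | intermediate
5 | (3S,4S)-3-allyl-4-isobutyl-5,7-dimethoxychroman-2-one | CC(C)C[C@@H]1c2c(OC)cc(OC)cc2OC(=O)[C@H]1CC=C | intermediate
6 | lithium enolate of 5 | CC(C)C[C@@H]1c2c(OC)cc(OC)cc2OC(O[Li])=C1CC=C | intermediate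
7 | (3R,4R)-3-allyl-4-isobutyl-5,7-dimethoxy-3-methylchroman-2-one | CC(C)C[C@@H]1c2c(OC)cc(OC)cc2OC(=O)[C@]1(C)CC=C | intermediate
8 | (3R,4R)-3-allyl-4-isobutyl-5,7-dimethoxy-3-methylchroman-2-ol, both anomers | CC(C)C[C@@H]1c2c(OC)cc(OC)cc2OC(O)[C@]1(C)CC=C | intermediate
9 | (2R)-2-methyl-2-[(1R)-3-methyl-1-(2,4,6-trimethoxyphenyl)butyl]pent-4-enal | CC(C)C[C@H](c1c(OC)cc(OC)cc1OC)[C@@](C)(CC=C)C=O | intermediate
10 | (4R)-5,5-dimethoxy-4-methyl-4-[(1R)-3-methyl-1-(2,4,6-trimethoxyphenyl)butyl]pent-1-ene | CC(C)C[C@H](c1c(OC)cc(OC)cc1OC)[C@@](C)(CC=C)C(OC)OC | intermediate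
11 | (3R)-4,4-dimethoxy-3-methyl-3-[(1R)-3-methyl-1-(2,4,6-trimethoxyphenyl)butyl]butanal | CC(C)C[C@H](c1c(OC)cc(OC)cc1OC)[C@@](C)(CC=O)C(OC)OC | intermediate
12 | (3R)-4,4-dimethoxy-3-methyl-3-[(1R)-3-methyl-1-(2,4,6-trimethoxyphenyl)butyl]butan-1-ol | CC(C)C[C@H](c1c(OC)cc(OC)cc1OC)[C@@](C)(CCO)C(OC)OC | intermediate
13 | 2-[(3R,4R)-3-(dimethoxymethyl)-1-iodo-3,6-dimethylheptan-4-yl]-1,3,5-trimethoxybenzene (C9 iodide; C1 R, C7′ R) | CC(C)C[C@H](c1c(OC)cc(OC)cc1OC)[C@@](C)(CCI)C(OC)OC | intermediate
14 | cyclohex-2-en-1-one | O=C1C=CCCC1 | starting material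
15 | isopropenylmagnesium bromide | CC(=C)[Mg]Br | starting material
16 | bromomagnesium (3S)-3-(prop-1-en-2-yl)cyclohex-1-en-1-olate | CC(=C)[C@@H]1C=C(O[Mg]Br)CCC1 | intermediate
17 | (2R,3S)-2-[(3R,4R)-3-(dimethoxymethyl)-3,6-dimethyl-4-(2,4,6-trimethoxyphenyl)heptyl]-3-(prop-1-en-2-yl)cyclohexan-1-one (C7 S, C8 R, trans) | CC(C)C[C@H](c1c(OC)cc(OC)cc1OC)[C@@](C)(CC[C@H]1C(=O)CCC[C@@H]1C(C)=C)C(OC)OC | intermediate
18 | potassium (5S,6R)-6-[(3R,4R)-3-(dimethoxymethyl)-3,6-dimethyl-4-(2,4,6-trimethoxyphenyl)heptyl]-5-(prop-1-en-2-yl)cyclohex-1-en-1-olate | CC(C)C[C@H](c1c(OC)cc(OC)cc1OC)[C@@](C)(CC[C@H]1C(O[K])=CCC[C@@H]1C(C)=C)C(OC)OC | intermediate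
19 | (5S,6R)-6-[(3R,4R)-3-(dimethoxymethyl)-3,6-dimethyl-4-(2,4,6-trimethoxyphenyl)heptyl]-5-(prop-1-en-2-yl)cyclohex-1-en-1-yl trifluoromethanesulfonate | CC(C)C[C@H](c1c(OC)cc(OC)cc1OC)[C@@](C)(CC[C@H]1C(OS(=O)(=O)C(F)(F)F)=CCC[C@@H]1C(C)=C)C(OC)OC | intermediate
20 | (2R)-2-methyl-2-[(1R)-3-methyl-1-(2,4,6-trimethoxyphenyl)butyl]-4-[(1R,6S)-6-(prop-1-en-2-yl)-2-(trifluoromethanesulfonyloxy)cyclohex-2-en-1-yl]butanal | CC(C)C[C@H](c1c(OC)cc(OC)cc1OC)[C@@](C)(CC[C@H]1C(OS(=O)(=O)C(F)(F)F)=CCC[C@@H]1C(C)=C)C=O | intermediate
21 | (2R,4aR,5S)-2-methyl-2-[(1S)-3-methyl-1-(2,4,6-trimethoxyphenyl)butyl]-5-(prop-1-en-2-yl)-1,2,3,4,4a,5,6,7-octahydronaphthalen-1-ol, both carbinol epimers | CC(C)C[C@H](c1c(OC)cc(OC)cc1OC)[C@]1(C)C(O)C2=CCC[C@H](C(C)=C)[C@H]2CC1 | intermediate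
22 | (2R,4aR,5S)-2-methyl-2-[(1R)-3-methyl-1-(2,4,6-trimethoxyphenyl)butyl]-5-(prop-1-en-2-yl)-3,4,4a,5,6,7-hexahydronaphthalen-1(2H)-one | CC(C)C[C@H](c1c(OC)cc(OC)cc1OC)[C@]1(C)C(=O)C2=CCC[C@H](C(C)=C)[C@H]2CC1 | intermediate
23 | lithium (2R,4aR,5S,8R)-2,8-dimethyl-2-[(1S)-3-methyl-1-(2,4,6-trimethoxyphenyl)butyl]-5-(prop-1-en-2-yl)-2,3,4,4a,5,6,7,8-octahydronaphthalen-1-olate | CC(C)C[C@H](c1c(OC)cc(OC)cc1OC)[C@]1(C)C(O[Li])=C2[C@H](C)CC[C@H](C(C)=C)[C@H]2CC1 | intermediate
24 | (2R,4aR,5S,8R)-2,8-dimethyl-2-[(1S)-3-methyl-1-(2,4,6-trimethoxyphenyl)butyl]-5-(prop-1-en-2-yl)-2,3,4,4a,5,6,7,8-octahydronaphthalen-1-yl trifluoromethanesulfonate | CC(C)C[C@H](c1c(OC)cc(OC)cc1OC)[C@]1(C)C(OS(=O)(=O)C(F)(F)F)=C2[C@H](C)CC[C@H](C(C)=C)[C@H]2CC1 | intermediate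
25 | (2S,4aR,5S,8R)-2,8-dimethyl-2-[(1S)-3-methyl-1-(2,4,6-trimethoxyphenyl)butyl]-5-(prop-1-en-2-yl)-2,3,4,4a,5,6,7,8-octahydronaphthalene | CC(C)C[C@H](c1c(OC)cc(OC)cc1OC)[C@]1(C)C=C2[C@H](C)CC[C@H](C(C)=C)[C@H]2CC1 | intermediate
26 | 2-[(1S,4R,6S,8aR)-4,6-dimethyl-6-[(1S)-3-methyl-1-(2,4,6-trimethoxyphenyl)butyl]-1,2,3,4,6,7,8,8a-octahydronaphthalen-1-yl]propan-2-ol | CC(C)C[C@H](c1c(OC)cc(OC)cc1OC)[C@]1(C)C=C2[C@H](C)CC[C@H](C(C)(C)O)[C@H]2CC1 | intermediate
27 | C3′-lithio derivative of the lithium alkoxide of 26 | CC(C)C[C@H](c1c(OC)c([Li])c(OC)cc1OC)[C@]1(C)C=C2[C@H](C)CC[C@H](C(C)(C)O[Li])[C@H]2CC1 | intermediate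
28 | C3′-[(dimethylamino)(lithiooxy)methyl] derivative of the lithium alkoxide of 26 (aminal carbon unassigned) | CC(C)C[C@H](c1c(OC)c(C(O[Li])N(C)C)c(OC)cc1OC)[C@]1(C)C=C2[C@H](C)CC[C@H](C(C)(C)O[Li])[C@H]2CC1 | intermediate
29 | C5′-lithio derivative of 28 | CC(C)C[C@H](c1c(OC)c(C(O[Li])N(C)C)c(OC)c([Li])c1OC)[C@]1(C)C=C2[C@H](C)CC[C@H](C(C)(C)O[Li])[C@H]2CC1 | intermediate
30 | C3′,C5′-bis[(dimethylamino)(lithiooxy)methyl] derivative of the lithium alkoxide of 26 | CC(C)C[C@H](c1c(OC)c(C(O[Li])N(C)C)c(OC)c(C(O[Li])N(C)C)c1OC)[C@]1(C)C=C2[C@H](C)CC[C@H](C(C)(C)O[Li])[C@H]2CC1 | intermediate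
31 | 2,4,6-trimethoxy-5-[(1S)-1-[(2S,4aR,5S,8R)-5-(2-hydroxypropan-2-yl)-2,8-dimethyl-2,3,4,4a,5,6,7,8-octahydronaphthalen-2-yl]-3-methylbutyl]benzene-1,3-dicarbaldehyde | CC(C)C[C@H](c1c(OC)c(C=O)c(OC)c(C=O)c1OC)[C@]1(C)C=C2[C@H](C)CC[C@H](C(C)(C)O)[C@H]2CC1 | intermediate
32 | 2,4,6-trihydroxy-5-[(1S)-1-[(2S,4aR,5S,8R)-5-(2-hydroxypropan-2-yl)-2,8-dimethyl-2,3,4,4a,5,6,7,8-octahydronaphthalen-2-yl]-3-methylbutyl]benzene-1,3-dicarbaldehyde (CNP0200991.2) | CC(C)C[C@H](c1c(O)c(C=O)c(O)c(C=O)c1O)[C@]1(C)C=C2[C@H](C)CC[C@H](C(C)(C)O)[C@H]2CC1 | target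

## Step count and least certain steps

Total: 18 steps. Longest linear sequence: 18 steps (1 → 32); 14 and 15 enter at step 9.

**Step 9 (key step).** Two processes may fail. The enantioselectivity of copper-catalysed addition of an sp2 Grignard reagent may be modest. The alkylation of the magnesium enolate by an unactivated primary iodide may be slow enough for proton exchange, polyalkylation or copper-mediated coupling of the iodide to compete. Fallback, setting out from 14 and 15 and returning at 17: the same conjugate addition is run with Me3SiCl present to give the silyl enol ether, trimethyl{[(3S)-3-(prop-1-en-2-yl)cyclohex-1-en-1-yl]oxy}silane F1, which is isolated so that its enantiomeric purity can be checked. MeLi in THF then releases lithium (3S)-3-(prop-1-en-2-yl)cyclohex-1-en-1-olate F2, which is alkylated with 13 in THF–HMPA. The two bonds are then made in separate operations through a regiodefined lithium enolate, the standard way of alkylating conjugate-addition enolates with unactivated halides.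

**Step 1.** The 5-methoxy group is peri to the reacting carbon and both methoxy groups donate into the enoate, so addition may be slow and the uncatalysed background reaction may erode selectivity. Fallback, setting out from 1 and returning at 3: ligand-free addition of 2 (CuI, Me3SiCl, THF) gives racemic 4-isobutyl-5,7-dimethoxychroman-2-one F3. Dehydrogenation (DDQ, dioxane, reflux) gives 4-isobutyl-5,7-dimethoxycoumarin F4. Copper hydride-catalysed asymmetric conjugate reduction (Cu(OAc)2, DTBM-SEGPHOS, polymethylhydrosiloxane, t-BuOH) then sets C7′ by delivery of the small hydride instead of the alkyl group.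

**Step 14.** Facial selectivity at C4 may be poor if ring B reacts through a non-chair geometry, and O-triflation of the hindered, copper-bound enolate may be incomplete. Fallback, setting out from 17 and returning at 25 (it bypasses steps 10–15): kinetic enolisation of 17 toward C4 (LiN(i-Pr)2, −78 °C) and axial methylation with MeI give (2R,3S,6R)-2-[(3R,4R)-3-(dimethoxymethyl)-3,6-dimethyl-4-(2,4,6-trimethoxyphenyl)heptyl]-6-methyl-3-(prop-1-en-2-yl)cyclohexan-1-one F5, separated from its C4 epimer. Acetal hydrolysis as in step 11 gives keto aldehyde F6. Intramolecular McMurry coupling (TiCl3, Zn–Cu couple, DME, reflux) then forms C2=C3 and ring A directly.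

**Step 16.** Loss of chemoselectivity would show up as hydrogen-atom transfer to the C2=C3 alkene or as over-oxidation at the allylic or benzylic positions. Fallback, setting out from 25 and returning at 26: ionic Markovnikov hydration by oxymercuration (Hg(OAc)2, THF–H2O), which strongly prefers the unhindered 1,1-disubstituted alkene, gives the organomercurial, acetoxymercurio alcohol F7. NaBH4/NaOH demercuration then gives 26 and also removes any mercury taken up by the electron-rich arene.

**Step 18.** The third demethylation requires expulsion of a multiply charged aryloxide and may stall, and prolonged heating with thiolate may degrade the aldehydes. Fallback, setting out from 31 and returning at 32 (no new compound, F0): chelation-directed cleavage with MgI2·OEt2 in toluene at 80 °C. Magnesium bound between each formyl oxygen and the adjacent methoxy oxygen activates the methyl group toward iodide, so the reaction no longer depends on a free thiolate or a strongly basic medium.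

## Further compounds

F1 | step 9 | trimethyl{[(3S)-3-(prop-1-en-2-yl)cyclohex-1-en-1-yl]oxy}silane | CC(=C)[C@@H]1C=C(O[Si](C)(C)C)CCC1
F2 | step 9 | lithium (3S)-3-(prop-1-en-2-yl)cyclohex-1-en-1-olate | CC(=C)[C@@H]1C=C(O[Li])CCC1
F3 | step 1 | racemic 4-isobutyl-5,7-dimethoxychroman-2-one | CC(C)CC1CC(=O)Oc2cc(OC)cc(OC)c12
F4 | step 1 | 4-isobutyl-5,7-dimethoxycoumarin | CC(C)Cc1cc(=O)oc2cc(OC)cc(OC)c12
F5 | step 14 | (2R,3S,6R)-2-[(3R,4R)-3-(dimethoxymethyl)-3,6-dimethyl-4-(2,4,6-trimethoxyphenyl)heptyl]-6-methyl-3-(prop-1-en-2-yl)cyclohexan-1-one | CC(C)C[C@H](c1c(OC)cc(OC)cc1OC)[C@@](C)(CC[C@H]1C(=O)[C@H](C)CC[C@@H]1C(C)=C)C(OC)OC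
F6 | step 14 | (2R)-2-methyl-2-[(1R)-3-methyl-1-(2,4,6-trimethoxyphenyl)butyl]-4-[(1R,3R,6S)-3-methyl-2-oxo-6-(prop-1-en-2-yl)cyclohexyl]butanal | CC(C)C[C@H](c1c(OC)cc(OC)cc1OC)[C@@](C)(CC[C@H]1C(=O)[C@H](C)CC[C@@H]1C(C)=C)C=O
F7 | step 16 | acetoxymercurio alcohol from 25: C11 bearing OH, CH3 and CH2HgOAc (C11 unassigned) | CC(C)C[C@H](c1c(OC)cc(OC)cc1OC)[C@]1(C)C=C2[C@H](C)CC[C@H](C(C)(O)C[Hg]OC(C)=O)[C@H]2CC1
F0 | step 18 | none | none
A1 | alternative 1 | dimethyl 2,4,6-trihydroxyisophthalate carrying the terpene at C5, C11 triethylsilyl ether | CC(C)C[C@H](c1c(O)c(C(=O)OC)c(O)c(C(=O)OC)c1O)[C@]1(C)C=C2[C@H](C)CC[C@H](C(C)(C)O[Si](CC)(CC)CC)[C@H]2CC1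
A2 | alternative 1 | terpene-substituted malonyl dichloride | CC(C)C[C@H](C(C(Cl)=O)C(Cl)=O)[C@]1(C)C=C2[C@H](C)CC[C@H](C(C)(C)O[Si](CC)(CC)CC)[C@H]2CC1
A3 | alternative 1 | dimethyl 3-oxopentanedioate | COC(=O)CC(=O)CC(=O)OC
A4 | alternative 2 | cis-fused octalone with C2 ketone and C6=C7 alkene, C11 triethylsilyl ether | CC(C)C[C@H](c1c(OC)cc(OC)cc1OC)[C@]1(C)C(=O)[C@H]2[C@H](C)CC=C(C(C)(C)O[Si](CC)(CC)CC)[C@H]2CC1
A5 | alternative 2 | (E)-propenyl ketone tethered to the (Z)-configured 2-substituted diene | CC(C)C[C@H](c1c(OC)cc(OC)cc1OC)[C@@](C)(CC/C=C(/C=C)C(C)(C)O[Si](CC)(CC)CC)C(=O)/C=C/C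
A6 | alternative 3 | octalone with C2 ketone and C5=C6 alkene, C11 triethylsilyl ether | CC(C)C[C@H](c1c(OC)cc(OC)cc1OC)[C@]1(C)C(=O)[C@@H]2[C@H](C)C=C[C@H](C(C)(C)O[Si](CC)(CC)CC)[C@H]2CC1
A7 | alternative 3 | ring A ketone bearing the (Z)-allylic methyl carbonate side chain at C8 | CC(C)C[C@H](c1c(OC)cc(OC)cc1OC)[C@]1(C)C(=O)C[C@H](CC1)[C@H](/C=C\[C@@H](C)OC(=O)OC)C(C)(C)O[Si](CC)(CC)CC
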